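**Retrosynthetic overview**

- The target is a central 3-acetyl-2,4,6-trihydroxybenzene ring joined through two CH2 groups to two outer rings that are not alike. With C1 = the butyryl carbon and C5 = the bridge carbon in both, ring A carries 2-OH, 3-Me, 4-OMe, 6-OH and ring B carries 2-OMe, 3-Me, 4-OH, 6-OH.
- Last cuts: the two butyryl C–C bonds (one equivalent of butanoyl chloride at the single free CH of each outer ring) and all O-protecting groups.
- Each outer ring is cut by the same three bonds, C5–C6, C3–C4 and C6–C1, into a central-ring arm ArCH2–C≡C–OR and a 3-alkoxy-2-methylcyclobutenone. The feature used is the alternation of oxygen-bearing carbons (C2, C4, C6) with carbon-bearing ones (C1, C3, C5) in both outer rings; the alkyne oxygen lands on C4, the cyclobutenone oxygen on C2 and the ketene oxygen on C6.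
- Ring order: central ring (bought), then ring B (adamantyloxy-alkyne arm + 3-methoxycyclobutenone, step 12), then ring A (methoxy-alkyne arm + 3-benzyloxycyclobutenone, step 19).
- The arms come from twofold formylation of 2,4,6-trihydroxyacetophenone, benzylic bromides and Stille coupling with alkoxyethynylstannanes; both cyclobutenones come from one 2-methylcyclobutane-1,3-dione enol.

Key step: step 19

Remark on the chemistry: ring A needs a methyl on the alkyne-derived oxygen (C4) and a free hydroxyl on the cyclobutenone-derived oxygen (C2), whereas ring B needs the reverse. One cyclobutenone therefore cannot serve both arms, and two cyclobutenones offered to two ynol ethers at once would pair at random. The benzannulation is thus run once from each arm, so the ynol ether that enters the key step already carries ring B in place of a second alkyne.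

**Step 1**
Reactants: 1 2,4,6-trihydroxyacetophenone
Product: 3 5-acetyl-2,4,6-trihydroxybenzene-1,3-dicarbaldehyde, via bis(chloromethoxymethyl) intermediate 2 (not isolated)
Conditions: Cl2CHOMe, TiCl4, CH2Cl2, 0 °C → rt; then ice/1 M HCl
Reagents that add atoms: dichloromethyl methyl ether, COC(Cl)Cl; water, O
Why: Rieche formylation, in which the TiCl4-activated dichloromethyl ether attacks the two free, strongly activated ring carbons (the third is blocked by the acetyl group) and aqueous work-up hydrolyses the α-chloro ether 2 to the dialdehyde.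

**Step 2**
Reactants: 3 5-acetyl-2,4,6-trihydroxybenzene-1,3-dicarbaldehyde
Product: 4 5-acetyl-2,4,6-tris(benzyloxy)benzene-1,3-dicarbaldehyde
Conditions: BnBr, K2CO3, DMF, 50 °C
Reagents that add atoms: benzyl bromide, BrCc1ccccc1
Why: Williamson O-benzylation of three phenoxides that are vinylogous carboxylates (each flanked by two carbonyl groups); every ring carbon is substituted, so C-alkylation would cost the aromaticity.

**Step 3**
Reactants: 4 5-acetyl-2,4,6-tris(benzyloxy)benzene-1,3-dicarbaldehyde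
Product: 5 1-[2,4,6-tris(benzyloxy)-3,5-bis(hydroxymethyl)phenyl]ethanone
Conditions: NaBH4, THF/MeOH, −20 °C
Reagents that add atoms: none
Why: Chemoselective borohydride reduction, since the aldehydes are far more electrophilic than the twisted, di-ortho-substituted aryl methyl ketone, which should stay untouched at low temperature.

**Step 4**
Reactants: 5 1-[2,4,6-tris(benzyloxy)-3,5-bis(hydroxymethyl)phenyl]ethanone
Product: 6 1-[2,4,6-tris(benzyloxy)-3-({[tert-butyl(dimethyl)silyl]oxy}methyl)-5-(hydroxymethyl)phenyl]ethanone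
Conditions: NaH (1.0 equiv), THF, 0 °C; TBSCl (1.0 equiv), rt
Reagents that add atoms: tert-butyl(chloro)dimethylsilane, CC(C)(C)[Si](C)(C)Cl
Why: Monosilylation of a symmetric diol through its monosodium alkoxide; the two CH2OH groups are equivalent, so any mono-ether is the same compound, the outcome is at best statistical, and unreacted 5 and the bis-silyl ether (after desilylation) are recycled.

**Step 5**
Reactants: 6 1-[2,4,6-tris(benzyloxy)-3-({[tert-butyl(dimethyl)silyl]oxy}methyl)-5-(hydroxymethyl)phenyl]ethanone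
Product: 7 1-[2,4,6-tris(benzyloxy)-3-(bromomethyl)-5-({[tert-butyl(dimethyl)silyl]oxy}methyl)phenyl]ethanone
Conditions: CBr4, PPh3, CH2Cl2, 0 °C
Reagents that add atoms: tetrabromomethane, BrC(Br)(Br)Br
Why: Appel bromination of the primary benzylic alcohol under neutral conditions that spare the silyl ether, the benzyl ethers and the ketone; the easily ionised bromide is used at once.

**Step 6**
Reactants: 8 adamantan-1-ol; 9 trichloroethylene
Product: 10 1-{[(E)-1,2-dichloroethenyl]oxy}adamantane
Conditions: KH, THF, 0 °C → rt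
Reagents that add atoms: none
Why: Known alkoxide/trichloroethylene route to 1,2-dichlorovinyl ethers, in which the potassium alkoxide eliminates HCl to dichloroacetylene and adds to it anti, giving the E isomer.

**Step 7**
Reactants: 10 1-{[(E)-1,2-dichloroethenyl]oxy}adamantane
Product: 13 tributyl[(1-adamantyloxy)ethynyl]stannane, via chloroalkynyl ether 11 (not isolated), via lithium adamantyloxyacetylide 12 (not isolated)
Conditions: n-BuLi (2.2 equiv), THF, −78 → −40 °C; Bu3SnCl, −78 °C → rt
Reagents that add atoms: tributyltin chloride, CCCC[Sn](Cl)(CCCC)CCCC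
Why: Elimination of LiCl gives 11, chlorine–lithium exchange gives the acetylide 12 and Bu3SnCl traps it at carbon; the 1-adamantyl group is chosen because it cannot be lost by retro-ene fragmentation on heating (a bridgehead alkene would result) and is later removed by acid.

**Step 8**
Reactants: 7 1-[2,4,6-tris(benzyloxy)-3-(bromomethyl)-5-({[tert-butyl(dimethyl)silyl]oxy}methyl)phenyl]ethanone; 13 tributyl[(1-adamantyloxy)ethynyl]stannane
Product: 14 1-[3-[3-(1-adamantyloxy)prop-2-yn-1-yl]-2,4,6-tris(benzyloxy)-5-({[tert-butyl(dimethyl)silyl]oxy}methyl)phenyl]ethanone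
Conditions: Pd(PPh3)4 (5 mol %), THF, 60 °C; aq. KF work-up
Reagents that add atoms: none
Why: Stille coupling (oxidative addition of zerovalent palladium into the benzylic C–Br bond, alkynyl transfer from tin, reductive elimination) forms the CH2–C(sp) bond without base or a free carbon nucleophile, so the enolisable acetyl group, the silyl ether and the ynol ether survive.

**Step 9**
Reactants: 15 propanoyl chloride; 16 ethoxyacetylene
Product: 18 3-ethoxy-4-methylcyclobut-2-en-1-one (racemic), via methylketene 17 (not isolated)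
Conditions: Et3N, Et2O, 0 °C → rt (15 added slowly)
Reagents that add atoms: none
Why: Dehydrochlorination gives methylketene, which adds [2+2] to the alkoxyalkyne with the unsubstituted alkyne carbon on the ketene carbonyl carbon, a known route to 3-ethoxycyclobutenones that places the methyl group on C4.

**Step 10**
Reactants: 18 3-ethoxy-4-methylcyclobut-2-en-1-one (racemic)
Product: 19 3-hydroxy-2-methylcyclobut-2-en-1-one
Conditions: 1 M HCl, THF, 0 °C → rt
Reagents that add atoms: water, O
Why: Acid hydrolysis of the vinylogous ester gives 2-methylcyclobutane-1,3-dione, which should settle as its more substituted conjugated enol; this moves the methyl group to C2, between the two oxygen-bearing carbons, where both benzannulations need it.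

**Step 11**
Reactants: 19 3-hydroxy-2-methylcyclobut-2-en-1-one
Product: 20 3-methoxy-2-methylcyclobut-2-en-1-one
Conditions: MeI, Ag2O, CH2Cl2, rt, dark
Reagents that add atoms: iodomethane, CI
Why: Silver-assisted O-alkylation of the strongly acidic enol (oxygen rather than C2 is alkylated); the enolate is symmetric, so either oxygen gives the same product.

**Step 12**
Reactants: 14 1-[3-[3-(1-adamantyloxy)prop-2-yn-1-yl]-2,4,6-tris(benzyloxy)-5-({[tert-butyl(dimethyl)silyl]oxy}methyl)phenyl]ethanone; 20 3-methoxy-2-methylcyclobut-2-en-1-one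
Product: 25 1-[3-{[2-(1-adamantyloxy)-6-hydroxy-4-methoxy-3-methylphenyl]methyl}-2,4,6-tris(benzyloxy)-5-({[tert-butyl(dimethyl)silyl]oxy}methyl)phenyl]ethanone, via vinylketene 21 (not isolated), via vinylcyclobutenone adduct 22 (not isolated), via dienylketene 23 (not isolated), via cyclohexadienone 24 (not isolated)
Conditions: toluene, 120 °C, sealed tube; then K2CO3, MeOH, rt
Reagents that add atoms: none
Why: Danheiser benzannulation (4π opening of 20 to 21, regioselective [2+2] with the ynol ether to 22, 4π opening to 23, 6π closure to 24, enolisation), in which the CH2-bearing alkyne carbon bonds to the ketene carbonyl carbon, so ring B receives OH on C6, the removable adamantyloxy group on C4, methyl on C3 and methoxy on C2.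

**Step 13**
Reactants: 25 1-[3-{[2-(1-adamantyloxy)-6-hydroxy-4-methoxy-3-methylphenyl]methyl}-2,4,6-tris(benzyloxy)-5-({[tert-butyl(dimethyl)silyl]oxy}methyl)phenyl]ethanone
Product: 26 1-[3-{[2-(1-adamantyloxy)-6-(benzyloxy)-4-methoxy-3-methylphenyl]methyl}-2,4,6-tris(benzyloxy)-5-({[tert-butyl(dimethyl)silyl]oxy}methyl)phenyl]ethanone
Conditions: BnBr, K2CO3, DMF, rt
Reagents that add atoms: benzyl bromide, BrCc1ccccc1
Why: Williamson benzylation of the only free phenol, so that it can neither be alkylated by the benzylic bromide of step 15 nor acylated by ketene in step 19.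

**Step 14**
Reactants: 26 1-[3-{[2-(1-adamantyloxy)-6-(benzyloxy)-4-methoxy-3-methylphenyl]methyl}-2,4,6-tris(benzyloxy)-5-({[tert-butyl(dimethyl)silyl]oxy}methyl)phenyl]ethanone
Product: 27 1-[3-{[2-(1-adamantyloxy)-6-(benzyloxy)-4-methoxy-3-methylphenyl]methyl}-2,4,6-tris(benzyloxy)-5-(hydroxymethyl)phenyl]ethanone
Conditions: Bu4NF, THF, 0 °C
Reagents that add atoms: none
Why: Fluoride cleaves the Si–O bond of the primary silyl ether, while the aryl ethers and the ketone are inert.

**Step 15**
Reactants: 27 1-[3-{[2-(1-adamantyloxy)-6-(benzyloxy)-4-methoxy-3-methylphenyl]methyl}-2,4,6-tris(benzyloxy)-5-(hydroxymethyl)phenyl]ethanone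
Product: 28 1-[3-{[2-(1-adamantyloxy)-6-(benzyloxy)-4-methoxy-3-methylphenyl]methyl}-2,4,6-tris(benzyloxy)-5-(bromomethyl)phenyl]ethanone
Conditions: CBr4, PPh3, CH2Cl2, 0 °C
Reagents that add atoms: tetrabromomethane, BrC(Br)(Br)Br
Why: Appel bromination as in step 5; the neutral conditions keep the acid-labile adamantyl ether, and the bromide is coupled at once to forestall Friedel–Crafts self-alkylation of the electron-rich ring B.

**Step 16**
Reactants: 29 chloroacetaldehyde dimethyl acetal
Product: 31 tributyl(methoxyethynyl)stannane, via lithium methoxyacetylide 30 (not isolated)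
Conditions: LiNEt2 (3 equiv, from Et2NH and n-BuLi), THF, 0 °C; Bu3SnCl, −78 °C → rt
Reagents that add atoms: tributyltin chloride, CCCC[Sn](Cl)(CCCC)CCCC
Why: Three equivalents of amide base eliminate methanol and HCl and deprotonate the methoxyacetylene so formed (a known in-flask route to lithium alkoxyacetylides), and Bu3SnCl stannylates the acetylide carbon.

**Step 17**
Reactants: 28 1-[3-{[2-(1-adamantyloxy)-6-(benzyloxy)-4-methoxy-3-methylphenyl]methyl}-2,4,6-tris(benzyloxy)-5-(bromomethyl)phenyl]ethanone; 31 tributyl(methoxyethynyl)stannane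
Product: 32 1-[3-{[2-(1-adamantyloxy)-6-(benzyloxy)-4-methoxy-3-methylphenyl]methyl}-2,4,6-tris(benzyloxy)-5-(3-methoxyprop-2-yn-1-yl)phenyl]ethanone
Conditions: Pd(PPh3)4 (5 mol %), THF, 60 °C; aq. KF work-up
Reagents that add atoms: none
Why: Stille coupling as in step 8 installs the methoxy ynol ether arm under neutral conditions tolerated by the ketone and the adamantyl ether.

**Step 18**
Reactants: 19 3-hydroxy-2-methylcyclobut-2-en-1-one
Product: 33 3-(benzyloxy)-2-methylcyclobut-2-en-1-one
Conditions: BnBr, Ag2O, CH2Cl2, rt, dark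
Reagents that add atoms: benzyl bromide, BrCc1ccccc1
Why: Silver-mediated O-benzylation of the symmetric enolate, as in step 11, gives the vinylogous benzyl ester whose oxygen becomes the C2 hydroxyl of ring A.

**Step 19**
Reactants: 32 1-[3-{[2-(1-adamantyloxy)-6-(benzyloxy)-4-methoxy-3-methylphenyl]methyl}-2,4,6-tris(benzyloxy)-5-(3-methoxyprop-2-yn-1-yl)phenyl]ethanone; 33 3-(benzyloxy)-2-methylcyclobut-2-en-1-one
Product: 38 1-[3-{[2-(1-adamantyloxy)-6-(benzyloxy)-4-methoxy-3-methylphenyl]methyl}-2,4,6-tris(benzyloxy)-5-{[4-(benzyloxy)-6-hydroxy-2-methoxy-3-methylphenyl]methyl}phenyl]ethanone, via vinylketene 34 (not isolated), via vinylcyclobutenone adduct 35 (not isolated), via dienylketene 36 (not isolated), via cyclohexadienone 37 (not isolated)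
Conditions: toluene, 120 °C, sealed tube; then K2CO3, MeOH, rt
Reagents that add atoms: none
Why: At 120 °C 33 should open by 4π-electrocyclic cleavage of its C1–C4 bond to the vinylketene 34, and the alkyne of 32 adds to the ketene C=C bond in a [2+2] cycloaddition that forms the C5–C6 and C3–C4 bonds of ring A and gives the 4-vinylcyclobutenone 35. A second 4π opening gives the dienylketene 36, whose thermal disrotatory 6π-electrocyclisation forms the C6–C1 bond and closes ring A as the cyclohexadienone 37, and enolisation then gives the phenol 38. This is the Danheiser benzannulation of a cyclobutenone with an alkoxyalkyne, here with a 3-alkoxycyclobutenone as in step 12, so both outer rings are closed by the same three bonds from the two arms of the central ring. No stereocentre is created, because the quaternary carbon of 35 becomes an aromatic carbon. The step needs regioselectivity in the [2+2], and the ynol ether oxygen secures it: it makes the CH2-bearing alkyne carbon the nucleophile, which bonds to the ketene carbonyl carbon, so the new hydroxyl (C6) and the methoxy group (C4) flank the bridge carbon C5 while methyl and benzyloxy fall on C3 and C2. It also needs chemoselectivity for the single ynol ether, which the neutral, reagent-free conditions secure, since aryl ethers, the adamantyl ether and the hindered acetyl group do not react with a ketene and any aryl ester formed from 38 and excess 34 is cleaved by the K2CO3/MeOH treatment.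

**Step 20**
Reactants: 38 1-[3-{[2-(1-adamantyloxy)-6-(benzyloxy)-4-methoxy-3-methylphenyl]methyl}-2,4,6-tris(benzyloxy)-5-{[4-(benzyloxy)-6-hydroxy-2-methoxy-3-methylphenyl]methyl}phenyl]ethanone
Product: 39 1-[3-[(2,6-dihydroxy-4-methoxy-3-methylphenyl)methyl]-5-[(4,6-dihydroxy-2-methoxy-3-methylphenyl)methyl]-2,4,6-trihydroxyphenyl]ethanone
Conditions: BCl3, C6HMe5, CH2Cl2, −78 °C; then MeOH
Reagents that add atoms: none
Why: Lewis-acid debenzylation with BCl3 and pentamethylbenzene as cation scavenger should remove the five benzyl groups at −78 °C and ionise the tertiary adamantyl ether (the cation is caught as its chloride), while aryl methyl ethers not chelated to a carbonyl group are not cleaved at this temperature.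

**Step 21**
Reactants: 39 1-[3-[(2,6-dihydroxy-4-methoxy-3-methylphenyl)methyl]-5-[(4,6-dihydroxy-2-methoxy-3-methylphenyl)methyl]-2,4,6-trihydroxyphenyl]ethanone; 40 butanoyl chloride
Product: 41 1-[3-[(3-butanoyl-2,6-dihydroxy-4-methoxy-5-methylphenyl)methyl]-5-[(3-butanoyl-2,4-dihydroxy-6-methoxy-5-methylphenyl)methyl]-2,4,6-trihydroxyphenyl]ethanone
Conditions: 40 (2.2 equiv in all), AlCl3 (10 equiv), PhNO2/CH2Cl2, 0 °C → rt; then ice/1 M HCl
Reagents that add atoms: butanoyl chloride (the second equivalent of 40, which acylates the other outer ring), CCCC(Cl)=O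
Why: Twofold Friedel–Crafts acylation that consumes two equivalents of butanoyl chloride, one at the single unsubstituted carbon (C1) of each outer ring, which is activated by its ortho and para oxygens, while the central ring is fully substituted and the phenols are held as aluminium phenoxides, which suppresses O-acylation.

**Compound list**

1 | 2,4,6-trihydroxyacetophenone | CC(=O)c1c(O)cc(O)cc1O | starting material
2 | 1-{3,5-bis[chloro(methoxy)methyl]-2,4,6-trihydroxyphenyl}ethanone (titanium-bound, mixture of diastereomers) | CC(=O)c1c(O)c(C(Cl)OC)c(O)c(C(Cl)OC)c1O | intermediate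
3 | 5-acetyl-2,4,6-trihydroxybenzene-1,3-dicarbaldehyde | CC(=O)c1c(O)c(C=O)c(O)c(C=O)c1O | intermediate
4 | 5-acetyl-2,4,6-tris(benzyloxy)benzene-1,3-dicarbaldehyde | CC(=O)c1c(OCc2ccccc2)c(C=O)c(OCc2ccccc2)c(C=O)c1OCc1ccccc1 | intermediate
5 | 1-[2,4,6-tris(benzyloxy)-3,5-bis(hydroxymethyl)phenyl]ethanone | CC(=O)c1c(OCc2ccccc2)c(CO)c(OCc2ccccc2)c(CO)c1OCc1ccccc1 | intermediate
6 | 1-[2,4,6-tris(benzyloxy)-3-({[tert-butyl(dimethyl)silyl]oxy}methyl)-5-(hydroxymethyl)phenyl]ethanone | CC(=O)c1c(OCc2ccccc2)c(CO[Si](C)(C)C(C)(C)C)c(OCc2ccccc2)c(CO)c1OCc1ccccc1 | intermediate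
7 | 1-[2,4,6-tris(benzyloxy)-3-(bromomethyl)-5-({[tert-butyl(dimethyl)silyl]oxy}methyl)phenyl]ethanone | CC(=O)c1c(OCc2ccccc2)c(CO[Si](C)(C)C(C)(C)C)c(OCc2ccccc2)c(CBr)c1OCc1ccccc1 | intermediate
8 | adamantan-1-ol | OC12CC3CC(CC(C3)C1)C2 | starting material
9 | trichloroethylene | ClC=C(Cl)Cl | starting material
10 | 1-{[(E)-1,2-dichloroethenyl]oxy}adamantane | Cl/C=C(/Cl)OC12CC3CC(CC(C3)C1)C2 | intermediate
11 | 1-[(chloroethynyl)oxy]adamantane | ClC#COC12CC3CC(CC(C3)C1)C2 | intermediate
12 | lithium (1-adamantyloxy)acetylide | [Li]C#COC12CC3CC(CC(C3)C1)C2 | intermediate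
13 | tributyl[(1-adamantyloxy)ethynyl]stannane | CCCC[Sn](CCCC)(CCCC)C#COC12CC3CC(CC(C3)C1)C2 | intermediate
14 | 1-[3-[3-(1-adamantyloxy)prop-2-yn-1-yl]-2,4,6-tris(benzyloxy)-5-({[tert-butyl(dimethyl)silyl]oxy}methyl)phenyl]ethanone | CC(=O)c1c(OCc2ccccc2)c(CO[Si](C)(C)C(C)(C)C)c(OCc2ccccc2)c(CC#COC23CC4CC(CC(C4)C2)C3)c1OCc1ccccc1 | intermediate
15 | propanoyl chloride | CCC(Cl)=O | starting material
16 | ethoxyacetylene | CCOC#C | starting material
17 | methylketene (prop-1-en-1-one) | CC=C=O | intermediate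
18 | 3-ethoxy-4-methylcyclobut-2-en-1-one (racemic) | CCOC1=CC(=O)C1C | intermediate
19 | 3-hydroxy-2-methylcyclobut-2-en-1-one (enol of 2-methylcyclobutane-1,3-dione) | CC1=C(O)CC1=O | intermediate
20 | 3-methoxy-2-methylcyclobut-2-en-1-one | COC1=C(C)C(=O)C1 | intermediate
21 | 3-methoxy-2-methylbuta-1,3-dien-1-one | COC(=C)C(C)=C=O | intermediate
22 | 2-(arylmethyl)-3-(1-adamantyloxy)-4-(1-methoxyethenyl)-4-methylcyclobut-2-en-1-one, aryl = central ring of 14 (racemic) | CC(=O)c1c(OCc2ccccc2)c(CO[Si](C)(C)C(C)(C)C)c(OCc2ccccc2)c(CC2=C(OC34CC5CC(CC(C5)C3)C4)C(C)(C(=C)OC)C2=O)c1OCc1ccccc1 | intermediate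
23 | 2-(arylmethyl)-3-(1-adamantyloxy)-5-methoxy-4-methylhexa-1,3,5-trien-1-one, aryl = central ring of 14 (ketene and vinyl groups cis) | CC(=O)c1c(OCc2ccccc2)c(CO[Si](C)(C)C(C)(C)C)c(OCc2ccccc2)c(CC(=C=O)/C(OC23CC4CC(CC(C4)C2)C3)=C(C)\C(=C)OC)c1OCc1ccccc1 | intermediate
24 | 2-(arylmethyl)-3-(1-adamantyloxy)-5-methoxy-4-methylcyclohexa-2,4-dien-1-one, aryl = central ring of 14 | CC(=O)c1c(OCc2ccccc2)c(CO[Si](C)(C)C(C)(C)C)c(OCc2ccccc2)c(CC2=C(OC34CC5CC(CC(C5)C3)C4)C(C)=C(OC)CC2=O)c1OCc1ccccc1 | intermediate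
25 | 1-[3-{[2-(1-adamantyloxy)-6-hydroxy-4-methoxy-3-methylphenyl]methyl}-2,4,6-tris(benzyloxy)-5-({[tert-butyl(dimethyl)silyl]oxy}methyl)phenyl]ethanone | CC(=O)c1c(OCc2ccccc2)c(CO[Si](C)(C)C(C)(C)C)c(OCc2ccccc2)c(Cc2c(O)cc(OC)c(C)c2OC34CC5CC(CC(C5)C3)C4)c1OCc1ccccc1 | intermediate
26 | 1-[3-{[2-(1-adamantyloxy)-6-(benzyloxy)-4-methoxy-3-methylphenyl]methyl}-2,4,6-tris(benzyloxy)-5-({[tert-butyl(dimethyl)silyl]oxy}methyl)phenyl]ethanone | CC(=O)c1c(OCc2ccccc2)c(CO[Si](C)(C)C(C)(C)C)c(OCc2ccccc2)c(Cc2c(OCc3ccccc3)cc(OC)c(C)c2OC34CC5CC(CC(C5)C3)C4)c1OCc1ccccc1 | intermediate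
27 | 1-[3-{[2-(1-adamantyloxy)-6-(benzyloxy)-4-methoxy-3-methylphenyl]methyl}-2,4,6-tris(benzyloxy)-5-(hydroxymethyl)phenyl]ethanone | CC(=O)c1c(OCc2ccccc2)c(CO)c(OCc2ccccc2)c(Cc2c(OCc3ccccc3)cc(OC)c(C)c2OC34CC5CC(CC(C5)C3)C4)c1OCc1ccccc1 | intermediate
28 | 1-[3-{[2-(1-adamantyloxy)-6-(benzyloxy)-4-methoxy-3-methylphenyl]methyl}-2,4,6-tris(benzyloxy)-5-(bromomethyl)phenyl]ethanone | CC(=O)c1c(OCc2ccccc2)c(CBr)c(OCc2ccccc2)c(Cc2c(OCc3ccccc3)cc(OC)c(C)c2OC34CC5CC(CC(C5)C3)C4)c1OCc1ccccc1 | intermediate
29 | chloroacetaldehyde dimethyl acetal (2-chloro-1,1-dimethoxyethane) | COC(CCl)OC | starting material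
30 | lithium methoxyacetylide | [Li]C#COC | intermediate
31 | tributyl(methoxyethynyl)stannane | CCCC[Sn](CCCC)(CCCC)C#COC | intermediate
32 | 1-[3-{[2-(1-adamantyloxy)-6-(benzyloxy)-4-methoxy-3-methylphenyl]methyl}-2,4,6-tris(benzyloxy)-5-(3-methoxyprop-2-yn-1-yl)phenyl]ethanone | CC(=O)c1c(OCc2ccccc2)c(CC#COC)c(OCc2ccccc2)c(Cc2c(OCc3ccccc3)cc(OC)c(C)c2OC34CC5CC(CC(C5)C3)C4)c1OCc1ccccc1 | intermediate
33 | 3-(benzyloxy)-2-methylcyclobut-2-en-1-one | CC1=C(OCc2ccccc2)CC1=O | intermediate
34 | 3-(benzyloxy)-2-methylbuta-1,3-dien-1-one | CC(=C=O)C(=C)OCc1ccccc1 | intermediate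
35 | 2-(arylmethyl)-4-[1-(benzyloxy)ethenyl]-3-methoxy-4-methylcyclobut-2-en-1-one, aryl = central ring of 32 (racemic) | CC(=O)c1c(OCc2ccccc2)c(CC2=C(OC)C(C)(C(=C)OCc3ccccc3)C2=O)c(OCc2ccccc2)c(Cc2c(OCc3ccccc3)cc(OC)c(C)c2OC34CC5CC(CC(C5)C3)C4)c1OCc1ccccc1 | intermediate
36 | 2-(arylmethyl)-5-(benzyloxy)-3-methoxy-4-methylhexa-1,3,5-trien-1-one, aryl = central ring of 32 (ketene and vinyl groups cis) | CC(=O)c1c(OCc2ccccc2)c(CC(=C=O)/C(OC)=C(C)\C(=C)OCc2ccccc2)c(OCc2ccccc2)c(Cc2c(OCc3ccccc3)cc(OC)c(C)c2OC34CC5CC(CC(C5)C3)C4)c1OCc1ccccc1 | intermediate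
37 | 2-(arylmethyl)-5-(benzyloxy)-3-methoxy-4-methylcyclohexa-2,4-dien-1-one, aryl = central ring of 32 | CC(=O)c1c(OCc2ccccc2)c(CC2=C(OC)C(C)=C(OCc3ccccc3)CC2=O)c(OCc2ccccc2)c(Cc2c(OCc3ccccc3)cc(OC)c(C)c2OC34CC5CC(CC(C5)C3)C4)c1OCc1ccccc1 | intermediate
38 | 1-[3-{[2-(1-adamantyloxy)-6-(benzyloxy)-4-methoxy-3-methylphenyl]methyl}-2,4,6-tris(benzyloxy)-5-{[4-(benzyloxy)-6-hydroxy-2-methoxy-3-methylphenyl]methyl}phenyl]ethanone | CC(=O)c1c(OCc2ccccc2)c(Cc2c(O)cc(OCc3ccccc3)c(C)c2OC)c(OCc2ccccc2)c(Cc2c(OCc3ccccc3)cc(OC)c(C)c2OC34CC5CC(CC(C5)C3)C4)c1OCc1ccccc1 | intermediate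
39 | 1-[3-[(2,6-dihydroxy-4-methoxy-3-methylphenyl)methyl]-5-[(4,6-dihydroxy-2-methoxy-3-methylphenyl)methyl]-2,4,6-trihydroxyphenyl]ethanone | CC(=O)c1c(O)c(Cc2c(O)cc(O)c(C)c2OC)c(O)c(Cc2c(O)cc(OC)c(C)c2O)c1O | intermediate
40 | butanoyl chloride | CCCC(Cl)=O | starting material
41 | 1-[3-[(3-butanoyl-2,6-dihydroxy-4-methoxy-5-methylphenyl)methyl]-5-[(3-butanoyl-2,4-dihydroxy-6-methoxy-5-methylphenyl)methyl]-2,4,6-trihydroxyphenyl]ethanone | CCCC(=O)c1c(O)c(C)c(OC)c(Cc2c(O)c(Cc3c(O)c(C)c(OC)c(C(=O)CCC)c3O)c(O)c(C(C)=O)c2O)c1O | target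

**Step count**

Total: 21 steps. Longest linear sequence: 14 steps (1, 2, 3, 4, 5, 8, 12, 13, 14, 15, 17, 19, 20, 21).

**Steps most likely to fail**

Step 19 (key step). The 4π opening of the vinylogous-ester cyclobutenone 33 may be slower than the loss of the ynol ether arm of 32 at 120 °C (hydration by traces of water, prototropic shift to the allenyl ether, oligomerisation with the ketene), and the new phenol may be acylated by 34. The fallback sets out from alcohol 27 and forms the CH2–ring A bond by Friedel–Crafts benzylation instead of building ring A. Alcohol 27 and purchased aspidinol, 1-(2,6-dihydroxy-4-methoxy-3-methylphenyl)butan-1-one, in hexafluoropropan-2-ol (cat. TsOH if needed, rt) should alkylate the only free ring carbon of aspidinol and give the protected trimer with ring A already butyrylated, 1-[3-{[2-(1-adamantyloxy)-6-(benzyloxy)-4-methoxy-3-methylphenyl]methyl}-2,4,6-tris(benzyloxy)-5-[(3-butanoyl-2,4-dihydroxy-6-methoxy-5-methylphenyl)methyl]phenyl]ethanone F4. BCl3/C6HMe5 as in step 20 should give the mono-butyryl heptaphenol F5, and acylation of its one remaining free ring carbon (ring B) with one equivalent of 40 under the conditions of step 21 comes back to the route at 41.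

Step 12. The bulky adamantyloxy group next to a disubstituted ketene carbon may slow the second C–C bond of the [2+2], or 20 may not open before 14 decomposes. The fallback sets out from 14 and makes the same vinylketene 21 at room temperature by 1,4-dehydrochlorination instead of electrocyclic opening. Methyl 2-methylacetoacetate with HC(OMe)3 and cat. H2SO4 should give methyl (E)-3-methoxy-2-methylbut-2-enoate F1, LiOH the acid (E)-3-methoxy-2-methylbut-2-enoic acid F2, and oxalyl chloride the acid chloride (E)-3-methoxy-2-methylbut-2-enoyl chloride F3. Slow addition of F3 to 14 and Et3N in CH2Cl2 at rt should give the adduct 22, and heating at 80 °C in toluene takes 22 through 23 and 24 to 25, where the route is rejoined.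

Step 21. With seven free phenols and AlCl3 the methoxy group that becomes ortho to the new ketone in ring B may lose its methyl, the CH2 bridges may be cleaved or migrate under acid, and phenols may be O-acylated. The fallback sets out from 39 and uses a Houben–Hoesch acylation: butanenitrile (two equivalents), ZnCl2 and HCl gas in Et2O at 0 °C should give the bis(ketiminium chloride) F6, which is hydrolysed in warm water to 41.

**Further compounds**

F1 | step 12 | methyl (E)-3-methoxy-2-methylbut-2-enoate | COC(=O)/C(C)=C(/OC)C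
F2 | step 12 | (E)-3-methoxy-2-methylbut-2-enoic acid | OC(=O)/C(C)=C(/OC)C
F3 | step 12 | (E)-3-methoxy-2-methylbut-2-enoyl chloride | ClC(=O)/C(C)=C(/OC)C
F4 | step 19 | 1-[3-{[2-(1-adamantyloxy)-6-(benzyloxy)-4-methoxy-3-methylphenyl]methyl}-2,4,6-tris(benzyloxy)-5-[(3-butanoyl-2,4-dihydroxy-6-methoxy-5-methylphenyl)methyl]phenyl]ethanone | CC(=O)c1c(OCc2ccccc2)c(Cc2c(O)c(C(=O)CCC)c(O)c(C)c2OC)c(OCc2ccccc2)c(Cc2c(OCc3ccccc3)cc(OC)c(C)c2OC34CC5CC(CC(C5)C3)C4)c1OCc1ccccc1
F5 | step 19 | 1-[3-[(3-butanoyl-2,4-dihydroxy-6-methoxy-5-methylphenyl)methyl]-5-[(2,6-dihydroxy-4-methoxy-3-methylphenyl)methyl]-2,4,6-trihydroxyphenyl]ethanone | CC(=O)c1c(O)c(Cc2c(O)c(C(=O)CCC)c(O)c(C)c2OC)c(O)c(Cc2c(O)cc(OC)c(C)c2O)c1O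
F6 | step 21 | bis(ketiminium chloride) of 41 at both butanoyl carbons | CCCC(=[NH2+])c1c(O)c(C)c(OC)c(Cc2c(O)c(Cc3c(O)c(C)c(OC)c(C(=[NH2+])CCC)c3O)c(O)c(C(C)=O)c2O)c1O.[Cl-].[Cl-]
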